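A catalyst cannot turn quicker than its waits add up, so I time the waits in this flask.

substrate 1.0 M; reagent 1.05 M; free catalyst 25 mM; time 40 s

    reagent + free catalyst → catalyst intermediate A (k1 = 2.64 L mol⁻¹ s⁻¹)
    substrate + catalyst intermediate A → catalyst intermediate B (k2 = 2.63 L mol⁻¹ s⁻¹)
    catalyst intermediate B ⇌ free catalyst + product (K3 = 0.793 M, k3 = 2.25 s⁻¹)

- the state of affairs at 40 s: stopped, and by what, or still going (forward and back rates have come level / no working catalyst is left / it is still moving / the reagent has run out first / all of the substrate has reacted)
- conversion of substrate at 40 s
- amount of product at 40 s, in percent of the substrate charged

- the reaction counts as stopped when no species that holds the substrate changes by six tenths of a point or more over the second half of the time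
- run time (flask): 40 s

1. Each turn waits on reagent, on substrate and on the release of product. At the charge these waits are 0.361 s, 0.380 s and 0.444 s. Their sum is the turn time at the charge, 1.19 s; its reciprocal is the turnover frequency.

2. Bound from above: the waits lengthen as the charges fall, so in this flask 40 s buys at most 33.7 turns per catalyst, which is product worth 84.4% of the substrate charged.

3. To tighten this, I let the way back of the last step stretch the reagent wait by one plus [product]/0.793 M. With the catalyst forms steady, the turn time then curves upward with product, and the time to reach a given [product] is the area under it, divided by the catalyst charged.

4. The midpoint rule undercuts that area. Reaching 0.600 M of product takes at least 40.4 s, longer than 40 s, so in this reckoning product stays under 60.0% of the substrate charged.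

5. The chord overshoots the area. The catalyst forms can hold back up to 25 mM of substrate and of reagent, so I take that off both. Reaching 0.500 M of product then takes at most 36.3 s, and even with 1.19 s added for start-up that is shorter than 40 s. In this reckoning product therefore passes 50.0% of the substrate charged.

6. Below 0.600 M of product, the second half of the time still adds at least 17 percentage points, so I call this flask still moving.

7. The forecast says it is still moving, with 57% conversion and 56% product, and that product lies inside my bracket. Its ground is that the substrate is “still changing far faster than the stopping threshold”.

8. The flask gives it is still moving, with 57.3% conversion and 56.4% product. At 40.0 s it still holds 43% of its substrate and 45% of its reagent. That product is 22.6 turns per catalyst, against the ceiling of 33.7. The neighbour charged with 0.010 M of free catalyst has the same 1.19 s and the same ceiling in turns, which there means 33.7% product. That neighbour holds 28.3% product, or 28.3 turns per catalyst.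

The rate constants were drawn at random within sensible limits; the rest is arithmetic.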